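**Strategy.** Both carboxyl carbons are disconnected from the aromatic rings, leading back to the carboxyl-free depside 13, 2,4-dihydroxy-3,6-dimethylphenyl 2-hydroxy-4-methoxy-6-methylbenzoate, with all three phenols free. The key step exploits C3 of ring A (benzoyl ring; the C–H between the C2 hydroxyl and C4 methoxy carbons) and C3' of ring B (aryloxy ring; its only C–H, ortho to the C4' hydroxyl, para to the C6' hydroxyl): each is the hydroxyl-directed nucleophilic carbon of its ring. One TiCl4-mediated Rieche formylation should create both aryl–carbonyl carbon bonds; a Lindgren chlorite oxidation then delivers the diacid. Depside 13 comes from benzyl-protected everninic acid and a benzyl-protected ring B phenol.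

Key step: step 8

Remark: everninic acid (7) is assumed to be purchasable as such. Ring A is numbered from the carbon bearing the ester carbonyl (C2 OH, C4 OMe, C5 H, C6 CH3) and ring B, with primes, from the carbon bearing the ester oxygen (C2' CH3, C4' OH, C5' CH3, C6' OH). The target is achiral. Species 2, 11 and 15 are drawn in their simplest salt or covalent form.

**Step 1**
Reactants: 1 2,5-dimethylresorcinol
Product: 3 2,4-dihydroxy-3,6-dimethylbenzaldehyde, via aryliminium chloride 2 (not isolated)
Conditions: POCl3, DMF, 0 °C to rt; then H2O, 50 °C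
Reagents that add atoms: N,N-dimethylformamide, CN(C)C=O (formyl carbon); water, O (formyl oxygen)
Why: Vilsmeier–Haack formylation; the chloroiminium ion attacks the only kind of free position of the symmetric resorcinol (C4 and C6 are equivalent, each ortho to one hydroxyl and para to the other), and the deactivated iminium salt 2 cannot react twice before it is hydrolysed to the aldehyde.

**Step 2**
Reactants: 3 2,4-dihydroxy-3,6-dimethylbenzaldehyde
Product: 4 2,4-bis(benzyloxy)-3,6-dimethylbenzaldehyde
Conditions: BnBr (2.4 equiv), K2CO3, DMF, 60 °C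
Reagents that add atoms: benzyl bromide, BrCc1ccccc1
Why: Williamson ether synthesis; both phenoxides, including the hydrogen-bonded one next to the formyl group, are O-benzylated in warm DMF, giving ethers that tolerate the peracid, base and acylation steps ahead and leave together by hydrogenolysis.

**Step 3**
Reactants: 4 2,4-bis(benzyloxy)-3,6-dimethylbenzaldehyde
Product: 6 2,4-bis(benzyloxy)-3,6-dimethylphenol, via aryl formate 5 (not isolated)
Conditions: mCPBA, CH2Cl2, 0 °C to rt; aq. Na2S2O3/NaHCO3 wash; then K2CO3 (cat.), MeOH, rt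
Reagents that add atoms: meta-chloroperoxybenzoic acid, O=C(OO)c1cccc(Cl)c1 (phenolic oxygen)
Why: Baeyer–Villiger oxidation (the peracid counterpart of the Dakin reaction, required because no free ortho or para hydroxyl is present); the electron-rich aryl group migrates in preference to hydride and the aryl formate is transesterified by methanol to release the phenol.

**Step 4**
Reactants: 7 2-hydroxy-4-methoxy-6-methylbenzoic acid (everninic acid)
Product: 8 benzyl 2-(benzyloxy)-4-methoxy-6-methylbenzoate
Conditions: BnBr (2.4 equiv), K2CO3, DMF, 60 °C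
Reagents that add atoms: benzyl bromide, BrCc1ccccc1
Why: Williamson etherification of the phenol with concurrent SN2 alkylation of the carboxylate; exhaustive benzylation avoids any selectivity question between the two acidic groups.

**Step 5**
Reactants: 8 benzyl 2-(benzyloxy)-4-methoxy-6-methylbenzoate
Product: 9 2-(benzyloxy)-4-methoxy-6-methylbenzoic acid
Conditions: KOH, DMSO–H2O, 90 °C; then aq. HCl, 0 °C
Reagents that add atoms: potassium hydroxide, [K+].[OH-] (carboxyl oxygen replacing the benzyloxy group)
Why: Saponification (base-mediated acyl–oxygen ester hydrolysis); poorly solvated hydroxide in aqueous DMSO overcomes the hindrance of the di-ortho-substituted benzoate while the aryl benzyl and methyl ethers are inert.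

**Step 6**
Reactants: 9 2-(benzyloxy)-4-methoxy-6-methylbenzoic acid; 6 2,4-bis(benzyloxy)-3,6-dimethylphenol
Product: 12 2,4-bis(benzyloxy)-3,6-dimethylphenyl 2-(benzyloxy)-4-methoxy-6-methylbenzoate, via acid chloride 10 (not isolated), via sodium phenoxide 11 (not isolated)
Conditions: 9, (COCl)2, DMF (cat.), CH2Cl2, 0 °C to rt, evaporate; 6, NaH, THF, 0 °C; combine, 0 °C to rt
Reagents that add atoms: none
Why: Acid chloride formation followed by O-acylation of a preformed phenoxide (anhydrous Schotten–Baumann-type esterification); only one carboxyl and one free hydroxyl are present, so a single ester can form, and the phenoxide is used because both partners are di-ortho-substituted.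

**Step 7**
Reactants: 12 2,4-bis(benzyloxy)-3,6-dimethylphenyl 2-(benzyloxy)-4-methoxy-6-methylbenzoate
Product: 13 2,4-dihydroxy-3,6-dimethylphenyl 2-hydroxy-4-methoxy-6-methylbenzoate
Conditions: H2 (1 atm), Pd/C, EtOAc, rt
Reagents that add atoms: none
Why: Catalytic hydrogenolysis of the three aryl benzyl ethers under neutral conditions; the hindered aryl ester is untouched and no base is present that could move the acyl group to the neighbouring C6' hydroxyl.

**Step 8**
Reactants: 13 2,4-dihydroxy-3,6-dimethylphenyl 2-hydroxy-4-methoxy-6-methylbenzoate; 14 dichloromethyl methyl ether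
Product: 16 3-formyl-4,6-dihydroxy-2,5-dimethylphenyl 3-formyl-2-hydroxy-4-methoxy-6-methylbenzoate, via bis(chloro ether) 15 (not isolated)
Conditions: TiCl4 (7 equiv), CH2Cl2, 0 °C; Cl2CHOMe (3 equiv), 0 °C to rt; then ice-cold 1 M HCl
Reagents that add atoms: dichloromethyl methyl ether, COC(Cl)Cl (both formyl carbons); water, O (both formyl oxygens, on hydrolytic work-up)
Why: Rieche formylation, a Friedel–Crafts alkylation by the methoxychlorocarbenium ion that TiCl4 abstracts from Cl2CHOMe, followed by hydrolysis of the two aryl chloro(methoxy)methyl groups of 15 to aldehydes on work-up. The closest known reaction type is the TiCl4-mediated ortho-formylation of phenols and of orsellinate-type salicylates. No ring is closed and no stereocentre is created in the product, the two chloro ether carbons of 15 being transient. The selectivity needed is C3 over C5 on ring A: the titanium phenoxide at O2, chelated to the ester carbonyl, binds the ether oxygen of the reagent and delivers the cation to the adjacent C3, which is also ortho to the C4 methoxy group, whereas C5 lies para to O2, beyond this delivery, and is flanked by the methoxy and C6 methyl groups. Ring B has a single C–H (C3'), ortho to the C4' titanium phenoxide and para to O6', and as the more electron-rich ring should react first; excess reagent drives the slower attack on the ester-bearing ring A, and each ring is too deactivated after one formyl group for a second. The di-ortho-substituted aryl ester should survive the Lewis acid at 0 °C, and since it was formed before any carboxyl group existed no protecting group is needed here or later.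

**Step 9**
Reactants: 16 3-formyl-4,6-dihydroxy-2,5-dimethylphenyl 3-formyl-2-hydroxy-4-methoxy-6-methylbenzoate
Product: 17 hypothamnolic acid, 3-[(3-carboxy-4,6-dihydroxy-2,5-dimethylphenoxy)carbonyl]-2-hydroxy-6-methoxy-4-methylbenzoic acid
Conditions: NaClO2, H2NSO3H, dioxane–H2O, 0 °C to rt
Reagents that add atoms: sodium chlorite, [Na+].[O-]Cl=O (one oxygen per aldehyde)
Why: Lindgren (Pinnick-type) chlorite oxidation; chlorous acid adds to each aldehyde and fragments to the carboxylic acid and hypochlorous acid, which sulfamic acid removes before it can chlorinate C5 of ring A or oxidise the phenols, while the cold acidic medium spares the depside ester and the decarboxylation-prone salicylic acids.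

**Compound list**
1 | 2,5-dimethylresorcinol | Cc1cc(O)c(C)c(O)c1 | starting material
2 | N-(2,4-dihydroxy-3,6-dimethylbenzylidene)-N,N-dimethyliminium chloride | C[N+](C)=Cc1c(O)c(C)c(O)cc1C.[Cl-] | intermediate
3 | 2,4-dihydroxy-3,6-dimethylbenzaldehyde | O=Cc1c(O)c(C)c(O)cc1C | intermediate
4 | 2,4-bis(benzyloxy)-3,6-dimethylbenzaldehyde | O=Cc1c(OCc2ccccc2)c(C)c(OCc2ccccc2)cc1C | intermediate
5 | 2,4-bis(benzyloxy)-3,6-dimethylphenyl formate | O=COc1c(OCc2ccccc2)c(C)c(OCc2ccccc2)cc1C | intermediate
6 | 2,4-bis(benzyloxy)-3,6-dimethylphenol | Oc1c(OCc2ccccc2)c(C)c(OCc2ccccc2)cc1C | intermediate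
7 | 2-hydroxy-4-methoxy-6-methylbenzoic acid (everninic acid) | COc1cc(C)c(C(=O)O)c(O)c1 | starting material
8 | benzyl 2-(benzyloxy)-4-methoxy-6-methylbenzoate | COc1cc(C)c(C(=O)OCc2ccccc2)c(OCc2ccccc2)c1 | intermediate
9 | 2-(benzyloxy)-4-methoxy-6-methylbenzoic acid | COc1cc(C)c(C(=O)O)c(OCc2ccccc2)c1 | intermediate
10 | 2-(benzyloxy)-4-methoxy-6-methylbenzoyl chloride | COc1cc(C)c(C(Cl)=O)c(OCc2ccccc2)c1 | intermediate
11 | sodium 2,4-bis(benzyloxy)-3,6-dimethylphenoxide | [Na+].[O-]c1c(OCc2ccccc2)c(C)c(OCc2ccccc2)cc1C | intermediate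
12 | 2,4-bis(benzyloxy)-3,6-dimethylphenyl 2-(benzyloxy)-4-methoxy-6-methylbenzoate | COc1cc(C)c(C(=O)Oc2c(OCc3ccccc3)c(C)c(OCc3ccccc3)cc2C)c(OCc2ccccc2)c1 | intermediate
13 | 2,4-dihydroxy-3,6-dimethylphenyl 2-hydroxy-4-methoxy-6-methylbenzoate | COc1cc(C)c(C(=O)Oc2c(C)cc(O)c(C)c2O)c(O)c1 | intermediate
14 | dichloromethyl methyl ether | COC(Cl)Cl | starting material
15 | 3-[chloro(methoxy)methyl]-4,6-dihydroxy-2,5-dimethylphenyl 3-[chloro(methoxy)methyl]-2-hydroxy-4-methoxy-6-methylbenzoate (titanium-bound, mixture of diastereomers) | COc1cc(C)c(C(=O)Oc2c(C)c(C(Cl)OC)c(O)c(C)c2O)c(O)c1C(Cl)OC | intermediate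
16 | 3-formyl-4,6-dihydroxy-2,5-dimethylphenyl 3-formyl-2-hydroxy-4-methoxy-6-methylbenzoate | COc1cc(C)c(C(=O)Oc2c(C)c(C=O)c(O)c(C)c2O)c(O)c1C=O | intermediate
17 | hypothamnolic acid | COc1cc(C)c(C(=O)Oc2c(C)c(C(=O)O)c(O)c(C)c2O)c(O)c1C(=O)O | target

**Step count**
Total steps: 9. Longest linear sequence: 7 steps (steps 1, 2, 3, 6, 7, 8, 9); steps 4 and 5 form the two-step ring A branch.

**Steps most likely to fail**

Step 8. The electrophile may attack C5 of ring A instead of C3, the reaction may stall once ring B alone has reacted, or the Lewis acid may promote acyl transfer to O6'. The fallback separates the two formylations and fixes the ring A site on the monomer by a mechanism that can only reach the carbon ortho to the hydroxyl. It sets out from 7 and 6 and returns at 16.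
- Everninic acid 7 is esterified at the carboxylate only (BnBr, KHCO3, DMF) to give benzyl 2-hydroxy-4-methoxy-6-methylbenzoate F1.
- Magnesium-mediated ortho-formylation of F1 (MgCl2, Et3N, paraformaldehyde, MeCN, reflux) passes through benzyl 2-hydroxy-3-(hydroxymethyl)-4-methoxy-6-methylbenzoate F2 (magnesium salt, not isolated), which transfers hydride to formaldehyde and gives benzyl 3-formyl-2-hydroxy-4-methoxy-6-methylbenzoate F3.
- Brief hydrogenolysis (H2, Pd/C, EtOAc, one equivalent of hydrogen) frees 3-formyl-2-hydroxy-4-methoxy-6-methylbenzoic acid F4.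
- DCC in toluene activates F4 as its O-acylisourea F5 (not isolated), which acylates phenol 6 to give 2,4-bis(benzyloxy)-3,6-dimethylphenyl 3-formyl-2-hydroxy-4-methoxy-6-methylbenzoate F6.
- Hydrogenolysis of the two benzyl ethers gives 2,4-dihydroxy-3,6-dimethylphenyl 3-formyl-2-hydroxy-4-methoxy-6-methylbenzoate F7.
- Rieche formylation of F7 (Cl2CHOMe, TiCl4, CH2Cl2, 0 °C), now needed only at the single free carbon of ring B, proceeds through the ring B chloro(methoxy)methyl compound F8 (not isolated) and gives 16 after hydrolysis.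

Step 6. Acylation between two di-ortho-substituted partners may be slow, so that the acid chloride is lost to moisture or sheds its ortho benzyl group under chloride attack. The fallback changes both the activation mode and the protecting-group plan. It sets out from 7 and 6 and returns at 13.
- Unprotected everninic acid 7 and phenol 6 are condensed with trifluoroacetic anhydride in toluene at rt through the mixed anhydride 2-hydroxy-4-methoxy-6-methylbenzoic trifluoroacetic anhydride F9 (not isolated); the chelated C2 hydroxyl does not compete as a nucleophile. This gives 2,4-bis(benzyloxy)-3,6-dimethylphenyl 2-hydroxy-4-methoxy-6-methylbenzoate F10.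
- Hydrogenolysis of F10 (H2, Pd/C, EtOAc) gives 13.

Step 9. Hypochlorous acid or chlorine oxides may chlorinate C5 of ring A or degrade the electron-rich phenolic rings before both aldehydes are consumed. The fallback masks the phenols as electron-withdrawing acetates during the oxidation. It sets out from 16 and returns at 17.
- Peracetylation of 16 (Ac2O, pyridine, DMAP cat., CH2Cl2) gives 4,6-diacetoxy-3-formyl-2,5-dimethylphenyl 2-acetoxy-3-formyl-4-methoxy-6-methylbenzoate F11.
- Pinnick oxidation (NaClO2, NaH2PO4, 2-methyl-2-butene, t-BuOH–H2O) gives the diacid 2-acetoxy-3-[(4,6-diacetoxy-3-carboxy-2,5-dimethylphenoxy)carbonyl]-6-methoxy-4-methylbenzoic acid F12.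
- Mild acetate cleavage (NH4OAc, aqueous MeOH, rt, then dilute HCl) removes the three unhindered aryl acetates and leaves the hindered depside ester, giving 17.

**Further compounds**
F1 | step 8 | benzyl 2-hydroxy-4-methoxy-6-methylbenzoate | COc1cc(C)c(C(=O)OCc2ccccc2)c(O)c1
F2 | step 8 | benzyl 2-hydroxy-3-(hydroxymethyl)-4-methoxy-6-methylbenzoate | COc1cc(C)c(C(=O)OCc2ccccc2)c(O)c1CO
F3 | step 8 | benzyl 3-formyl-2-hydroxy-4-methoxy-6-methylbenzoate | COc1cc(C)c(C(=O)OCc2ccccc2)c(O)c1C=O
F4 | step 8 | 3-formyl-2-hydroxy-4-methoxy-6-methylbenzoic acid | COc1cc(C)c(C(=O)O)c(O)c1C=O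
F5 | step 8 | O-(3-formyl-2-hydroxy-4-methoxy-6-methylbenzoyl)-N,N'-dicyclohexylisourea | COc1cc(C)c(C(=O)OC(=NC2CCCCC2)NC2CCCCC2)c(O)c1C=O
F6 | step 8 | 2,4-bis(benzyloxy)-3,6-dimethylphenyl 3-formyl-2-hydroxy-4-methoxy-6-methylbenzoate | COc1cc(C)c(C(=O)Oc2c(OCc3ccccc3)c(C)c(OCc3ccccc3)cc2C)c(O)c1C=O
F7 | step 8 | 2,4-dihydroxy-3,6-dimethylphenyl 3-formyl-2-hydroxy-4-methoxy-6-methylbenzoate | COc1cc(C)c(C(=O)Oc2c(C)cc(O)c(C)c2O)c(O)c1C=O
F8 | step 8 | 3-[chloro(methoxy)methyl]-4,6-dihydroxy-2,5-dimethylphenyl 3-formyl-2-hydroxy-4-methoxy-6-methylbenzoate | COc1cc(C)c(C(=O)Oc2c(C)c(C(Cl)OC)c(O)c(C)c2O)c(O)c1C=O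
F9 | step 6 | 2-hydroxy-4-methoxy-6-methylbenzoic trifluoroacetic anhydride | COc1cc(C)c(C(=O)OC(=O)C(F)(F)F)c(O)c1
F10 | step 6 | 2,4-bis(benzyloxy)-3,6-dimethylphenyl 2-hydroxy-4-methoxy-6-methylbenzoate | COc1cc(C)c(C(=O)Oc2c(OCc3ccccc3)c(C)c(OCc3ccccc3)cc2C)c(O)c1
F11 | step 9 | 4,6-diacetoxy-3-formyl-2,5-dimethylphenyl 2-acetoxy-3-formyl-4-methoxy-6-methylbenzoate | COc1cc(C)c(C(=O)Oc2c(C)c(C=O)c(OC(C)=O)c(C)c2OC(C)=O)c(OC(C)=O)c1C=O
F12 | step 9 | 2-acetoxy-3-[(4,6-diacetoxy-3-carboxy-2,5-dimethylphenoxy)carbonyl]-6-methoxy-4-methylbenzoic acid | COc1cc(C)c(C(=O)Oc2c(C)c(C(=O)O)c(OC(C)=O)c(C)c2OC(C)=O)c(OC(C)=O)c1C(=O)O
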